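## The problem

The target is a depsidone. Ring A (methyl, H, OH, CHO, ether O, ester carbonyl) and ring B are joined twice, by a diaryl ether oxygen and by an aryl ester, which closes the seven-membered dioxepinone ring C. A five-membered lactol (3-hydroxyphthalide, ring D) is fused to ring B, and the benzylic CH2O group of ring B carries a fumaric acid half ester.

Ring B is hexasubstituted with six different groups, and the ether oxygen lies between four ortho substituents. A late copper-mediated coupling of two finished arenes is therefore the weak point of classical depsidone routes.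

The only stereocentre is the lactol carbon, (R). It is a hemiacetal that opens to the formyl acid and recloses, no other stereocentre can control it, and it cannot be carried through a synthesis. It has to be set last, in the solid.

The aryl ester of ring C (alcoholysis), the benzylic fumarate next to a phenol (ionisation, conjugate addition, hydrogenation), two aryl aldehydes and the lactol exclude base, hydride and hydrogen at the end. The last unmasking must be one mild acid treatment.

The formyl and carboxyl groups on adjacent ring B carbons also interfere with each other: next to a tert-butyl ester, an acid-catalysed acetalisation would be intercepted by the ester carbonyl with loss of isobutene. The ring B aldehyde is therefore best introduced at a point where it never needs an acetal.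

The feature that opens the key step is in ring A. Its carbons C6 (methyl), C5 (H), C4 (oxygen) and C3 (formyl carbon) are C6, C5, C4 and C3 of a 4-oxygenated 6-methyl-2-pyrone. The remaining two, C2 with the ether oxygen and C1 with the carboxyl, are the two carbons of an aryloxypropiolate.

## Retrosynthesis

**Stereocentre.** Target 32 is cut back to the racemic lactol 29 through the crystalline ammonium salt 31 formed with amine 30. No covalent bond changes; the lactol epimerises in solution and one diastereomeric salt is asked to crystallise. Any earlier control would be erased by ring–chain tautomerism.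

**Global unmasking.** 29 comes from 28 by acid alone. The lactol C–O bond is cut back to a free aldehyde beside a tert-butyl ester, the two phenols to methoxymethyl ethers and the fumaric acid to its tert-butyl ester. Methyl ethers would need BCl3, which also cleaves benzylic esters; the acid-labile set needs only trifluoroacetic acid.

**Fumarate.** The benzylic ester C–O bond of 28 is cut to alcohol 26 and mono-tert-butyl fumarate 27. The acceptor and the labile benzylic ester thus enter after all organometallic, hydrogenation and fluoride steps. 26 comes from silyl ether 25.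

**Ring C.** The aryl ester C–O bond of 25 is cut to hydroxy acid 24. Closing the lactone after the ether exists turns a hindered esterification into a seven-membered ring closure. 24 comes from 23 by hydrogenolysis of one benzyl ether and one benzyl ester. A benzyl ester is chosen because a 2,6-disubstituted methyl benzoate cannot be hydrolysed, and a phenoxide cannot displace methoxide from it.

**Formyl groups.** Both aryl–CHO bonds of 23 are cut to diaryl ether 21: the ring A formyl to the C–Br bond, the ring B formyl to the C–H between the tert-butyl ester and the ether oxygen. Introducing both in one metalation/DMF operation means no aldehyde is present while organometallics are, and the alkyne and the cycloaddition stay free of a sixth ortho substituent.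

**Ring A (key cut).** Two C–C bonds of ring A in 21 are cut, giving benzyl aryloxypropiolate 16 and bromopyrone 19. Against an Ullmann coupling, the ether C–O bond is formed on a phenol, before ring A exists. The forward reaction must be regioselective: bromine next to the ether oxygen, carboxyl next to methyl.

**Ynol ether.** 16 is cut at the alkyne–carboxyl bond and the two C–Cl bonds to dichlorovinyl ether 12 and benzyl chloroformate 13. 12 is cut at the vinyl C–O bond to phenol 10 and trichloroethylene 11. The oxygen next to the phenol is a benzyl ether, because a silyl group would migrate between the catechol oxygens once its neighbour is a phenoxide.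

**Pyrone.** 19 comes from 4-hydroxy-6-methyl-2-pyrone 17 by O-alkylation (18) and bromination at C3.

**Ring B.** Phenol 10 is cut at the C–O bond to bromide 8, which comes from 7 by bromination at the only activated position. The CH2O carbon is traced through 6 and 5 to aldehyde 4, placed between the two oxygens of 3 by phenol-directed formylation. 3 and 2 lead back to 2,4-dihydroxybenzoic acid 1, which already holds the carboxyl and two of the three oxygens. Every substitution has one possible site.

## Roads not taken

**Alternative 1:** The cut is at the aryl–CH2 and CH2–O bonds of ring D. Pd(OAc)2 (divalent palladium) with K2HPO4 in CH2Br2 would annulate a depsidone carboxylic acid to phthalide A1 by carboxylate-directed C–H alkylation and lactonisation.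
- Merits: ring D is made catalytically on an intact tricycle, and ring B needs one carbon substituent fewer at the start. In ring B step count this road is shorter than the chosen one.
- Weak points: A1 is a phthalide, one oxidation level too low, with the CH2O carbon still a methyl group. Raising both means benzylic functionalisation in the presence of three benzylic sites (ring A methyl, ring B methyl, lactone CH2) and an aldehyde. The hindered diaryl ether is not addressed at all, and the aryl ester must survive phosphate at high temperature.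
- Comparison: the chosen plan pays with a longer ring B sequence, but sets every oxidation level before the rings are joined.

**Alternative 2:** The cut is at two C–C bonds of ring B. A 2-silyloxyfuran and an ynal ester would undergo Diels–Alder addition and oxa-bridge opening to the hexasubstituted formyl benzoate A2.
- Merits: as a ring B synthesis it is more convergent than steps 1 to 8 of the chosen route, and it delivers formyl, carboxyl and three differentiated oxygens in one step.
- Weak points: A2 carries a methyl group where the CH2O–fumarate must be. It also carries a silyl ether on a catechol oxygen, which will migrate once the neighbouring oxygen is a phenoxide. The regiochemistry of a tetrasubstituted furan with an unsymmetrical ynal is not secured. The diaryl ether and ring A remain to be made.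
- Comparison: this road could feed the chosen key step. Against its convergence the chosen plan sets aromatic substitutions of unambiguous regiochemistry and the correct CH2O oxidation level from step 3 on.

**Alternative 3:** The cut is at three C–C bonds of ring B. RhCl(PPh3)3 (monovalent rhodium) would cyclotrimerise a triyne tethered to ring A, closing ring B, ring C and the five-membered lactone at once to give A3.
- Merits: the highest convergence of all four roads, with both hard problems (hexasubstituted ring B, hindered ether) solved in one step.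
- Weak points: the triyne needs an aryl ynol ether and an alkynyl ester of the ring A acid on the same arene, plus an alkoxypropiolate. The alkynyl ester is an acylating agent that is unlikely to survive its own preparation. Closing a seven-membered ring during the cyclotrimerisation is unfavourable. A3 is again a phthalide, with an ethyl ether to be cleaved selectively.
- Comparison: it is shorter on paper, but rests on an unstable substrate class. The chosen plan uses a push–pull ynol ether ester and a pyrone, both stable and isolable.

Key step: step 13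

Assumption: the lactol carbon epimerises in solution by ring–chain tautomerism, so the (R) enantiomer can only be defined, delivered and stored as a crystalline solid.

## Route

Step 1
Reactants: 1 2,4-dihydroxybenzoic acid
Product: 2 tert-butyl 2,4-dihydroxybenzoate
Conditions: Me2NCH(Ot-Bu)2, toluene, 80 °C
Reagents that add atoms: N,N-dimethylformamide di-tert-butyl acetal, CN(C)C(OC(C)(C)C)OC(C)(C)C
Why: Esterification of a carboxylic acid with an amide acetal; the acid protonates the reagent and is alkylated by the tert-butyl cation equivalent, the less acidic phenols stay free.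

Step 2
Reactants: 2 tert-butyl 2,4-dihydroxybenzoate
Product: 3 tert-butyl 4-(benzyloxy)-2-hydroxybenzoate
Conditions: BnBr (1.05 equiv), K2CO3, acetone, reflux
Reagents that add atoms: benzyl bromide, BrCc1ccccc1
Why: Williamson ether synthesis; the 2-hydroxyl is hydrogen-bonded to the ester and flanked by it, so the 4-hydroxyl alkylates selectively.

Step 3
Reactants: 3 tert-butyl 4-(benzyloxy)-2-hydroxybenzoate
Product: 4 tert-butyl 4-(benzyloxy)-3-formyl-2-hydroxybenzoate
Conditions: MgCl2, Et3N, (CH2O)n, MeCN, reflux
Reagents that add atoms: formaldehyde (as paraformaldehyde), C=O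
Why: Magnesium-mediated ortho-formylation of a phenol (Casnati–Skattebøl reaction); the magnesium phenoxide delivers formaldehyde to the only free ortho position, which is also activated by the benzyloxy group, and a second formaldehyde accepts hydride.

Step 4
Reactants: 4 tert-butyl 4-(benzyloxy)-3-formyl-2-hydroxybenzoate
Product: 5 tert-butyl 4-(benzyloxy)-3-formyl-2-(methoxymethoxy)benzoate
Conditions: NaH, DMF, 0 °C; MOMCl, 0 °C to rt
Reagents that add atoms: chloromethyl methyl ether, COCCl
Why: O-alkylation of an acidic, doubly chelated phenoxide with a reactive chloromethyl ether; the acetal ether is stable to every later base, organometallic and hydrogenation step and falls in the final acid treatment.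

Step 5
Reactants: 5 tert-butyl 4-(benzyloxy)-3-formyl-2-(methoxymethoxy)benzoate
Product: 6 tert-butyl 4-(benzyloxy)-3-(hydroxymethyl)-2-(methoxymethoxy)benzoate
Conditions: NaBH4, THF–MeOH, 0 °C
Reagents that add atoms: none
Why: Borohydride reduction of an aryl aldehyde; the tert-butyl ester is untouched and is meta to the new alkoxide, so no lactone can form.

Step 6
Reactants: 6 tert-butyl 4-(benzyloxy)-3-(hydroxymethyl)-2-(methoxymethoxy)benzoate
Product: 7 tert-butyl 4-(benzyloxy)-3-{[(tert-butyldiphenylsilyl)oxy]methyl}-2-(methoxymethoxy)benzoate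
Conditions: TBDPSCl, imidazole, DMF, rt
Reagents that add atoms: tert-butyl(chloro)diphenylsilane, CC(C)(C)[Si](Cl)(c1ccccc1)c1ccccc1
Why: Silylation of a primary alcohol; the bulky silyl ether withstands carbonate, butyllithium, heat, magnesium reagents and hydrogenolysis and is removed by fluoride when the alcohol is needed.

Step 7
Reactants: 7 tert-butyl 4-(benzyloxy)-3-{[(tert-butyldiphenylsilyl)oxy]methyl}-2-(methoxymethoxy)benzoate
Product: 8 tert-butyl 4-(benzyloxy)-5-bromo-3-{[(tert-butyldiphenylsilyl)oxy]methyl}-2-(methoxymethoxy)benzoate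
Conditions: NBS, MeCN, 0 °C to rt, dark
Reagents that add atoms: N-bromosuccinimide, O=C1CCC(=O)N1Br
Why: Electrophilic aromatic bromination; C5 is ortho to the benzyloxy and para to the methoxymethoxy group, while the only other free position is ortho to the ester and deactivated.

Step 8
Reactants: 8 tert-butyl 4-(benzyloxy)-5-bromo-3-{[(tert-butyldiphenylsilyl)oxy]methyl}-2-(methoxymethoxy)benzoate
Product: 10 tert-butyl 4-(benzyloxy)-3-{[(tert-butyldiphenylsilyl)oxy]methyl}-5-hydroxy-2-(methoxymethoxy)benzoate, via pinacol boronate 9 (not isolated)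
Conditions: B2pin2, Pd(dppf)Cl2, KOAc, dioxane, 90 °C; then 30% H2O2, aq. NaOH, THF, 0 °C
Reagents that add atoms: bis(pinacolato)diboron, CC1(C)OB(OC1(C)C)B1OC(C)(C)C(C)(C)O1 (boron of 9); hydrogen peroxide, OO
Why: Miyaura borylation of an aryl bromide and oxidation of the aryl boronate with retention of the C–O position; the hindered tert-butyl ester and the silyl ether tolerate the brief cold alkaline peroxide.

Step 9
Reactants: 10 tert-butyl 4-(benzyloxy)-3-{[(tert-butyldiphenylsilyl)oxy]methyl}-5-hydroxy-2-(methoxymethoxy)benzoate; 11 trichloroethylene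
Product: 12 tert-butyl 4-(benzyloxy)-3-{[(tert-butyldiphenylsilyl)oxy]methyl}-5-{[(E)-1,2-dichloroethenyl]oxy}-2-(methoxymethoxy)benzoate
Conditions: K2CO3, DMF, 70 °C
Reagents that add atoms: none
Why: Addition of a phenoxide to dichloroacetylene formed in the flask from trichloroethylene and base; anti addition gives the (E)-dichlorovinyl ether, and the neighbouring benzyl ether cannot migrate as a silyl group would.

Step 10
Reactants: 12 tert-butyl 4-(benzyloxy)-3-{[(tert-butyldiphenylsilyl)oxy]methyl}-5-{[(E)-1,2-dichloroethenyl]oxy}-2-(methoxymethoxy)benzoate; 13 benzyl chloroformate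
Product: 16 tert-butyl 4-(benzyloxy)-5-{[3-(benzyloxy)-3-oxoprop-1-yn-1-yl]oxy}-3-{[(tert-butyldiphenylsilyl)oxy]methyl}-2-(methoxymethoxy)benzoate, via chloroethynyl ether 14 (not isolated), via lithium aryloxyacetylide 15 (not isolated)
Conditions: n-BuLi (2.2 equiv), Et2O, −78 to −40 °C; then 13, −78 °C to 0 °C
Reagents that add atoms: n-butyllithium, [Li]CCCC (lithium of 15)
Why: Dichlorovinyl ether route to ynol ethers: vinyl deprotonation and loss of LiCl give the chloroalkyne, chlorine–lithium exchange the acetylide, and C-acylation with a chloroformate the propiolate. These fast steps at −78 °C in ether should outrun addition to the tert-butyl ester.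

Step 11
Reactants: 17 4-hydroxy-6-methyl-2H-pyran-2-one
Product: 18 4-(methoxymethoxy)-6-methyl-2H-pyran-2-one
Conditions: MOMCl, i-Pr2NEt, CH2Cl2, 0 °C to rt
Reagents that add atoms: chloromethyl methyl ether, COCCl
Why: O-alkylation of the acidic vinylogous acid with a hard electrophile, which favours the 4-alkoxy-2-pyrone over C-alkylation.

Step 12
Reactants: 18 4-(methoxymethoxy)-6-methyl-2H-pyran-2-one
Product: 19 3-bromo-4-(methoxymethoxy)-6-methyl-2H-pyran-2-one
Conditions: NBS, NaHCO3, MeCN, rt, dark
Reagents that add atoms: N-bromosuccinimide, O=C1CCC(=O)N1Br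
Why: Electrophilic bromination of a 4-alkoxy-2-pyrone at C3, the enol ether beta-carbon between the carbonyl and the alkoxy group.

Step 13
Reactants: 16 tert-butyl 4-(benzyloxy)-5-{[3-(benzyloxy)-3-oxoprop-1-yn-1-yl]oxy}-3-{[(tert-butyldiphenylsilyl)oxy]methyl}-2-(methoxymethoxy)benzoate; 19 3-bromo-4-(methoxymethoxy)-6-methyl-2H-pyran-2-one
Product: 21 benzyl 2-[2-(benzyloxy)-5-(tert-butoxycarbonyl)-3-{[(tert-butyldiphenylsilyl)oxy]methyl}-4-(methoxymethoxy)phenoxy]-3-bromo-4-(methoxymethoxy)-6-methylbenzoate, via bridged bicyclic lactone 20 (not isolated)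
Conditions: 19 (3 equiv), BHT (cat.), toluene, 150 °C, sealed tube
Reagents that add atoms: none
Why: Diels–Alder addition of a 2-pyrone to an alkynoate followed by cycloreversion of CO2, a known route to benzoates. The pyrone reacts across C3 and C6; C3, made nucleophilic by the 4-alkoxy group and the ring oxygen, bonds to the alkyne carbon beta to the ester (the aryloxy carbon), and C6 bonds to the alpha carbon. The adduct 20 is a 2-oxabicyclo[2.2.2]octadienone that cannot persist at 150 °C and expels CO2 in a retro-[4+2] step, so ring A closes by a six-membered pericyclic addition and then aromatises. No stereocentre remains in 21. The selectivity needed is regiochemical, bromine beside the ether oxygen and carboxyl beside methyl; the polarisation of the push–pull alkyne and that of the 4-alkoxypyrone call for the same pairing under normal and inverse electron demand. The 3-bromo group makes the pyrone a more reactive, ambiphilic diene and becomes the handle for the formyl group. Leaving the ring B formyl group out until step 14 keeps one position ortho to the aryloxy oxygen free and the alkyne accessible. Excess of the cheap pyrone and a closed vessel compensate for the donor-substituted dienophile.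

Step 14
Reactants: 21 benzyl 2-[2-(benzyloxy)-5-(tert-butoxycarbonyl)-3-{[(tert-butyldiphenylsilyl)oxy]methyl}-4-(methoxymethoxy)phenoxy]-3-bromo-4-(methoxymethoxy)-6-methylbenzoate
Product: 23 benzyl 2-[2-(benzyloxy)-5-(tert-butoxycarbonyl)-3-{[(tert-butyldiphenylsilyl)oxy]methyl}-6-formyl-4-(methoxymethoxy)phenoxy]-3-formyl-4-(methoxymethoxy)-6-methylbenzoate, via bis(chloromagnesio) diaryl ether 22 (not isolated)
Conditions: TMPMgCl·LiCl, THF, 0 °C to rt; i-PrMgCl·LiCl, −15 to 0 °C; DMF, −20 °C to rt; aq. NH4Cl
Reagents that add atoms: N,N-dimethylformamide, CN(C)C=O; TMPMgCl·LiCl, CC1(C)CCCC(C)(C)N1[Mg]Cl.[Li+].[Cl-] (magnesium of 22); i-PrMgCl·LiCl, CC(C)[Mg]Cl.[Li+].[Cl-] (magnesium of 22)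
Why: Ester-directed ortho-magnesiation with a hindered magnesium amide at the ring B C–H flanked by the tert-butyl ester and the aryloxy oxygen, bromine–magnesium exchange at the ring A bromide flanked by two oxygens, and formylation of both arylmagnesium centres with DMF. No aldehyde exists until the quench, so none needs protection, and both esters are hindered and tolerated by these reagents.

Step 15
Reactants: 23 benzyl 2-[2-(benzyloxy)-5-(tert-butoxycarbonyl)-3-{[(tert-butyldiphenylsilyl)oxy]methyl}-6-formyl-4-(methoxymethoxy)phenoxy]-3-formyl-4-(methoxymethoxy)-6-methylbenzoate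
Product: 24 2-[5-(tert-butoxycarbonyl)-3-{[(tert-butyldiphenylsilyl)oxy]methyl}-6-formyl-2-hydroxy-4-(methoxymethoxy)phenoxy]-3-formyl-4-(methoxymethoxy)-6-methylbenzoic acid
Conditions: H2 (1 atm), Pd/C, EtOAc, rt, monitored
Reagents that add atoms: none
Why: Hydrogenolysis of a benzyl ester and an aryl benzyl ether in one operation; both aldehydes have two ortho substituents and should be reduced much more slowly in a neutral aprotic solvent.

Step 16
Reactants: 24 2-[5-(tert-butoxycarbonyl)-3-{[(tert-butyldiphenylsilyl)oxy]methyl}-6-formyl-2-hydroxy-4-(methoxymethoxy)phenoxy]-3-formyl-4-(methoxymethoxy)-6-methylbenzoic acid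
Product: 25 tert-butyl 9-{[(tert-butyldiphenylsilyl)oxy]methyl}-4,6-diformyl-3,8-bis(methoxymethoxy)-1-methyl-11-oxo-11H-dibenzo[b,e][1,4]dioxepine-7-carboxylate
Conditions: EDC·HCl, DMAP, CH2Cl2 (0.005 M), rt
Reagents that add atoms: none
Why: Carbodiimide lactonisation (Steglich conditions) of a 2-(2-hydroxyaryloxy)benzoic acid, the standard depsidone ring closure; the only free hydroxyl is held next to the activated acid by the ether, so the seven-membered ring forms in preference to oligomers.

Step 17
Reactants: 25 tert-butyl 9-{[(tert-butyldiphenylsilyl)oxy]methyl}-4,6-diformyl-3,8-bis(methoxymethoxy)-1-methyl-11-oxo-11H-dibenzo[b,e][1,4]dioxepine-7-carboxylate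
Product: 26 tert-butyl 4,6-diformyl-9-(hydroxymethyl)-3,8-bis(methoxymethoxy)-1-methyl-11-oxo-11H-dibenzo[b,e][1,4]dioxepine-7-carboxylate
Conditions: Bu4NF, AcOH (1:1), THF, 0 °C to rt
Reagents that add atoms: none
Why: Fluoride cleavage of a silyl ether; buffering with acetic acid keeps the medium non-basic so that the aryl ester of ring C is not opened by the liberated alkoxide.

Step 18
Reactants: 26 tert-butyl 4,6-diformyl-9-(hydroxymethyl)-3,8-bis(methoxymethoxy)-1-methyl-11-oxo-11H-dibenzo[b,e][1,4]dioxepine-7-carboxylate; 27 (2E)-4-tert-butoxy-4-oxobut-2-enoic acid (mono-tert-butyl fumarate)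
Product: 28 tert-butyl 9-({[(2E)-4-tert-butoxy-4-oxobut-2-enoyl]oxy}methyl)-4,6-diformyl-3,8-bis(methoxymethoxy)-1-methyl-11-oxo-11H-dibenzo[b,e][1,4]dioxepine-7-carboxylate
Conditions: EDC·HCl, DMAP (cat.), CH2Cl2, 0 °C to rt
Reagents that add atoms: none
Why: Steglich esterification of the only free hydroxyl, a primary benzylic alcohol; the (E) double bond is carried in unchanged from the half ester.

Step 19
Reactants: 28 tert-butyl 9-({[(2E)-4-tert-butoxy-4-oxobut-2-enoyl]oxy}methyl)-4,6-diformyl-3,8-bis(methoxymethoxy)-1-methyl-11-oxo-11H-dibenzo[b,e][1,4]dioxepine-7-carboxylate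
Product: 29 racemic lactol, (±) form of target 32 (both configurations at the lactol carbon)
Conditions: TFA–CH2Cl2 (1:2), H2O (2 equiv), 0 °C to rt
Reagents that add atoms: none
Why: Acidolysis of two tert-butyl esters and two methoxymethyl ethers in one operation; the freed ring B acid adds to the neighbouring aldehyde and closes the lactol (ring–chain tautomerism of a 2-formylbenzoic acid), which forms as the racemate.

Step 20
Reactants: 29 racemic lactol; 30 N,N-dimethyl-1-phenylethylamine
Product: 31 N,N-dimethyl-1-phenylethylammonium salt of the (R)-lactol (fumarate carboxylate as anion)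
Conditions: 30 (1.0 equiv, enantiomer giving the less soluble salt with the (R)-lactol), acetone–EtOAc, 40 °C to 20 °C, seeded slurry, 48 h; filtration
Reagents that add atoms: none
Why: Proposed new method: the lactol epimerises in solution through the open formyl acid while the less soluble diastereomeric salt of the remote fumaric acid group crystallises, so the whole material should converge on one configuration at the lactol carbon; the closest known reaction type is crystallisation-induced diastereomer transformation of epimerisable acids and acetal centres as salts or covalent derivatives; a tertiary amine is used because it cannot condense with the aldehydes; the stereocentre is set by the crystal lattice alone, and the amine enantiomer that deposits the (R) lactol is assigned by a test crystallisation.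

Step 21
Reactants: 31 N,N-dimethyl-1-phenylethylammonium salt of the (R)-lactol
Product: 32 target, (R) at the lactol carbon, (E) fumaric acid half ester
Conditions: 0.5 M aq. HCl, 0 °C, slurry; filtration, cold water wash, drying in vacuo
Reagents that add atoms: none
Why: Salt break by a strong acid in suspension; the free acid is insoluble in cold water, so the solid is converted without passing through a solution in which the lactol could epimerise.

## Compound list

1 | 2,4-dihydroxybenzoic acid | OC(=O)c1ccc(O)cc1O | starting material
2 | tert-butyl 2,4-dihydroxybenzoate | CC(C)(C)OC(=O)c1ccc(O)cc1O | intermediate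
3 | tert-butyl 4-(benzyloxy)-2-hydroxybenzoate | CC(C)(C)OC(=O)c1ccc(OCc2ccccc2)cc1O | intermediate
4 | tert-butyl 4-(benzyloxy)-3-formyl-2-hydroxybenzoate | CC(C)(C)OC(=O)c1ccc(OCc2ccccc2)c(C=O)c1O | intermediate
5 | tert-butyl 4-(benzyloxy)-3-formyl-2-(methoxymethoxy)benzoate | CC(C)(C)OC(=O)c1ccc(OCc2ccccc2)c(C=O)c1OCOC | intermediate
6 | tert-butyl 4-(benzyloxy)-3-(hydroxymethyl)-2-(methoxymethoxy)benzoate | CC(C)(C)OC(=O)c1ccc(OCc2ccccc2)c(CO)c1OCOC | intermediate
7 | tert-butyl 4-(benzyloxy)-3-{[(tert-butyldiphenylsilyl)oxy]methyl}-2-(methoxymethoxy)benzoate | CC(C)(C)OC(=O)c1ccc(OCc2ccccc2)c(CO[Si](c2ccccc2)(c2ccccc2)C(C)(C)C)c1OCOC | intermediate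
8 | tert-butyl 4-(benzyloxy)-5-bromo-3-{[(tert-butyldiphenylsilyl)oxy]methyl}-2-(methoxymethoxy)benzoate | CC(C)(C)OC(=O)c1cc(Br)c(OCc2ccccc2)c(CO[Si](c2ccccc2)(c2ccccc2)C(C)(C)C)c1OCOC | intermediate
9 | pinacol boronate: tert-butyl 4-(benzyloxy)-3-{[(tert-butyldiphenylsilyl)oxy]methyl}-2-(methoxymethoxy)-5-(4,4,5,5-tetramethyl-1,3,2-dioxaborolan-2-yl)benzoate | CC(C)(C)OC(=O)c1cc(B2OC(C)(C)C(C)(C)O2)c(OCc2ccccc2)c(CO[Si](c2ccccc2)(c2ccccc2)C(C)(C)C)c1OCOC | intermediate (not isolated)
10 | tert-butyl 4-(benzyloxy)-3-{[(tert-butyldiphenylsilyl)oxy]methyl}-5-hydroxy-2-(methoxymethoxy)benzoate (ring B phenol) | CC(C)(C)OC(=O)c1cc(O)c(OCc2ccccc2)c(CO[Si](c2ccccc2)(c2ccccc2)C(C)(C)C)c1OCOC | intermediate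
11 | trichloroethylene | ClC=C(Cl)Cl | starting material
12 | tert-butyl 4-(benzyloxy)-3-{[(tert-butyldiphenylsilyl)oxy]methyl}-5-{[(E)-1,2-dichloroethenyl]oxy}-2-(methoxymethoxy)benzoate | CC(C)(C)OC(=O)c1cc(O/C(Cl)=C\Cl)c(OCc2ccccc2)c(CO[Si](c2ccccc2)(c2ccccc2)C(C)(C)C)c1OCOC | intermediate
13 | benzyl chloroformate | O=C(Cl)OCc1ccccc1 | starting material
14 | chloroethynyl ether: tert-butyl 4-(benzyloxy)-3-{[(tert-butyldiphenylsilyl)oxy]methyl}-5-[(chloroethynyl)oxy]-2-(methoxymethoxy)benzoate | CC(C)(C)OC(=O)c1cc(OC#CCl)c(OCc2ccccc2)c(CO[Si](c2ccccc2)(c2ccccc2)C(C)(C)C)c1OCOC | intermediate (not isolated)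
15 | lithium aryloxyacetylide derived from 14 (lithium in place of chlorine) | CC(C)(C)OC(=O)c1cc(OC#C[Li])c(OCc2ccccc2)c(CO[Si](c2ccccc2)(c2ccccc2)C(C)(C)C)c1OCOC | intermediate (not isolated)
16 | benzyl 3-aryloxypropiolate: tert-butyl 4-(benzyloxy)-5-{[3-(benzyloxy)-3-oxoprop-1-yn-1-yl]oxy}-3-{[(tert-butyldiphenylsilyl)oxy]methyl}-2-(methoxymethoxy)benzoate | CC(C)(C)OC(=O)c1cc(OC#CC(=O)OCc2ccccc2)c(OCc2ccccc2)c(CO[Si](c2ccccc2)(c2ccccc2)C(C)(C)C)c1OCOC | intermediate
17 | 4-hydroxy-6-methyl-2H-pyran-2-one | Cc1cc(O)cc(=O)o1 | starting material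
18 | 4-(methoxymethoxy)-6-methyl-2H-pyran-2-one | COCOc1cc(C)oc(=O)c1 | intermediate
19 | 3-bromo-4-(methoxymethoxy)-6-methyl-2H-pyran-2-one | COCOc1cc(C)oc(=O)c1Br | intermediate
20 | bridged bicyclic lactone (2-oxabicyclo[2.2.2]octa-5,7-dien-3-one; bridgeheads carry Br and methyl, racemic) | CC12OC(=O)C(Br)(C(OCOC)=C1)C(Oc1cc(C(=O)OC(C)(C)C)c(OCOC)c(CO[Si](c3ccccc3)(c3ccccc3)C(C)(C)C)c1OCc1ccccc1)=C2C(=O)OCc1ccccc1 | intermediate (not isolated)
21 | benzyl 2-[2-(benzyloxy)-5-(tert-butoxycarbonyl)-3-{[(tert-butyldiphenylsilyl)oxy]methyl}-4-(methoxymethoxy)phenoxy]-3-bromo-4-(methoxymethoxy)-6-methylbenzoate | Cc1cc(OCOC)c(Br)c(Oc2cc(C(=O)OC(C)(C)C)c(OCOC)c(CO[Si](c3ccccc3)(c3ccccc3)C(C)(C)C)c2OCc2ccccc2)c1C(=O)OCc1ccccc1 | intermediate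
22 | bis(chloromagnesio) diaryl ether (MgCl in place of Br on ring A and of H between ester and ether oxygen on ring B) | Cc1cc(OCOC)c([Mg]Cl)c(Oc2c([Mg]Cl)c(C(=O)OC(C)(C)C)c(OCOC)c(CO[Si](c3ccccc3)(c3ccccc3)C(C)(C)C)c2OCc2ccccc2)c1C(=O)OCc1ccccc1 | intermediate (not isolated)
23 | benzyl 2-[2-(benzyloxy)-5-(tert-butoxycarbonyl)-3-{[(tert-butyldiphenylsilyl)oxy]methyl}-6-formyl-4-(methoxymethoxy)phenoxy]-3-formyl-4-(methoxymethoxy)-6-methylbenzoate | Cc1cc(OCOC)c(C=O)c(Oc2c(C=O)c(C(=O)OC(C)(C)C)c(OCOC)c(CO[Si](c3ccccc3)(c3ccccc3)C(C)(C)C)c2OCc2ccccc2)c1C(=O)OCc1ccccc1 | intermediate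
24 | 2-[5-(tert-butoxycarbonyl)-3-{[(tert-butyldiphenylsilyl)oxy]methyl}-6-formyl-2-hydroxy-4-(methoxymethoxy)phenoxy]-3-formyl-4-(methoxymethoxy)-6-methylbenzoic acid | Cc1cc(OCOC)c(C=O)c(Oc2c(C=O)c(C(=O)OC(C)(C)C)c(OCOC)c(CO[Si](c3ccccc3)(c3ccccc3)C(C)(C)C)c2O)c1C(=O)O | intermediate
25 | tert-butyl 9-{[(tert-butyldiphenylsilyl)oxy]methyl}-4,6-diformyl-3,8-bis(methoxymethoxy)-1-methyl-11-oxo-11H-dibenzo[b,e][1,4]dioxepine-7-carboxylate | Cc1cc(OCOC)c(C=O)c2c1C(=O)Oc1c(CO[Si](c3ccccc3)(c3ccccc3)C(C)(C)C)c(OCOC)c(C(=O)OC(C)(C)C)c(C=O)c1O2 | intermediate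
26 | tert-butyl 4,6-diformyl-9-(hydroxymethyl)-3,8-bis(methoxymethoxy)-1-methyl-11-oxo-11H-dibenzo[b,e][1,4]dioxepine-7-carboxylate | Cc1cc(OCOC)c(C=O)c2c1C(=O)Oc1c(CO)c(OCOC)c(C(=O)OC(C)(C)C)c(C=O)c1O2 | intermediate
27 | (2E)-4-tert-butoxy-4-oxobut-2-enoic acid (mono-tert-butyl fumarate) | CC(C)(C)OC(=O)/C=C/C(=O)O | starting material
28 | tert-butyl 9-({[(2E)-4-tert-butoxy-4-oxobut-2-enoyl]oxy}methyl)-4,6-diformyl-3,8-bis(methoxymethoxy)-1-methyl-11-oxo-11H-dibenzo[b,e][1,4]dioxepine-7-carboxylate | Cc1cc(OCOC)c(C=O)c2c1C(=O)Oc1c(COC(=O)/C=C/C(=O)OC(C)(C)C)c(OCOC)c(C(=O)OC(C)(C)C)c(C=O)c1O2 | intermediate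
29 | racemic lactol: depsidone 3-hydroxyphthalide with free phenols, ring A formyl group and (E)-fumaric acid half ester on the benzylic CH2O; lactol carbon unassigned | Cc1cc(O)c(C=O)c2c1C(=O)Oc1c(COC(=O)/C=C/C(=O)O)c(O)c3c(c1O2)C(O)OC3=O | intermediate
30 | N,N-dimethyl-1-phenylethylamine (one enantiomer; amine stereochemistry not shown here or in 31) | CC(N(C)C)c1ccccc1 | starting material
31 | N,N-dimethyl-1-phenylethylammonium salt of the (R)-lactol (fumarate carboxylate) | Cc1cc(O)c(C=O)c2c1C(=O)Oc1c(COC(=O)/C=C/C(=O)[O-])c(O)c3c(c1O2)[C@H](O)OC3=O.CC([NH+](C)C)c1ccccc1 | intermediate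
32 | target: the constitution of 29 with the lactol carbon (R) and the fumarate (E) | Cc1cc(O)c(C=O)c2c1C(=O)Oc1c(COC(=O)/C=C/C(=O)O)c(O)c3c(c1O2)[C@H](O)OC3=O | target

## Step count and risks

Total: 21 steps. Longest linear sequence: 19 steps (steps 1 to 10, then 13 to 21); steps 11 and 12 form the pyrone branch.

**Step 20 (Proposed new method).** Three things may go wrong. The diastereomeric salts may discriminate poorly, because the acid site is remote from the lactol. The amine may open the lactol to the achiral formyl carboxylate, which would then crystallise instead. Transient phenoxide formation next to the benzylic ester may cause loss of the fumarate.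

Fallback: the route is left at racemate 29, which is separated by preparative chromatography on a chiral stationary phase (cellulose tris(3,5-dimethylphenylcarbamate), acidified eluent, below room temperature). The (R) fraction is precipitated cold as solid 32, where the route is rejoined. The (S) fraction is left to re-equilibrate in solution and is recycled. No new compound is made.

**Step 13 (key step).** The donor-substituted alkyne may add too slowly, so that thermal decomposition of the ynol ether or loss of isobutene from the tert-butyl ester overtakes the cycloaddition.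

Fallback: the route is left at dichlorovinyl ether 12. Acetylide 15 is generated as in step 10 but quenched with DMF, giving the 3-aryloxypropynal F1, a stronger acceptor. F1 is heated with bromopyrone 19 at lower temperature and, after loss of CO2 with the same regiochemistry, gives the 3-bromo-2-aryloxybenzaldehyde F2. Pinnick oxidation (NaClO2, NaH2PO4, 2-methyl-2-butene) gives the benzoic acid F3, and benzylation with benzyl bromide and K2CO3 rejoins the route at 21.

**Step 14.** The C–H magnesiation may be incomplete or may go to ring A C5–H. One arylmagnesium centre may be lost on warming by elimination of the neighbouring aryloxide. The benzyl ester may be attacked during the slower bromine–magnesium exchange.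

Fallback: the route is left at phenol 10, and the ring B formyl group is installed before the ether is made.
- Magnesium-mediated ortho-formylation (MgCl2, Et3N, paraformaldehyde) gives the salicylaldehyde F4.
- Trichloroethylene and K2CO3 give its dichlorovinyl ether F5.
- The aldehyde is masked in the flask as its lithium α-amino alkoxide with LiN(Me)CH2CH2NMe2 before n-butyllithium and benzyl chloroformate are added; aqueous work-up gives the formyl propiolate F6.
- Cycloaddition with 19 gives the bromo diaryl ether F7.
- The ring B aldehyde of F7 is masked again in the same way, and bromine–magnesium exchange and DMF rejoin the route at 23.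

**Step 10.** Butyllithium may add to the tert-butyl ester, which here has only one ortho substituent, or deprotonate alpha to the benzyl ether oxygen in competition with the vinyl deprotonation.

Fallback: the route is left at phenol 10 and no alkyllithium is used. The phenoxide (Cs2CO3, DMF, with CuI and a diamine ligand if needed) is coupled with benzyl 3,3-dibromoacrylate to the 3-aryloxy-3-bromoacrylate F8, the known entry to bromo enol ethers from 1,1-dibromoalkenes. Dehydrobromination with t-BuOK in THF at low temperature rejoins the route at 16.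

## Further compounds

F0 | step 20 | none | none
F1 | step 13 | tert-butyl 4-(benzyloxy)-3-{[(tert-butyldiphenylsilyl)oxy]methyl}-2-(methoxymethoxy)-5-[(3-oxoprop-1-yn-1-yl)oxy]benzoate | CC(C)(C)OC(=O)c1cc(OC#CC=O)c(OCc2ccccc2)c(CO[Si](c2ccccc2)(c2ccccc2)C(C)(C)C)c1OCOC
F2 | step 13 | tert-butyl 4-(benzyloxy)-5-[2-bromo-6-formyl-3-(methoxymethoxy)-5-methylphenoxy]-3-{[(tert-butyldiphenylsilyl)oxy]methyl}-2-(methoxymethoxy)benzoate | Cc1cc(OCOC)c(Br)c(Oc2cc(C(=O)OC(C)(C)C)c(OCOC)c(CO[Si](c3ccccc3)(c3ccccc3)C(C)(C)C)c2OCc2ccccc2)c1C=O
F3 | step 13 | 2-[2-(benzyloxy)-5-(tert-butoxycarbonyl)-3-{[(tert-butyldiphenylsilyl)oxy]methyl}-4-(methoxymethoxy)phenoxy]-3-bromo-4-(methoxymethoxy)-6-methylbenzoic acid | Cc1cc(OCOC)c(Br)c(Oc2cc(C(=O)OC(C)(C)C)c(OCOC)c(CO[Si](c3ccccc3)(c3ccccc3)C(C)(C)C)c2OCc2ccccc2)c1C(=O)O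
F4 | step 14 | tert-butyl 4-(benzyloxy)-3-{[(tert-butyldiphenylsilyl)oxy]methyl}-6-formyl-5-hydroxy-2-(methoxymethoxy)benzoate | CC(C)(C)OC(=O)c1c(C=O)c(O)c(OCc2ccccc2)c(CO[Si](c2ccccc2)(c2ccccc2)C(C)(C)C)c1OCOC
F5 | step 14 | tert-butyl 4-(benzyloxy)-3-{[(tert-butyldiphenylsilyl)oxy]methyl}-5-{[(E)-1,2-dichloroethenyl]oxy}-6-formyl-2-(methoxymethoxy)benzoate | CC(C)(C)OC(=O)c1c(C=O)c(O/C(Cl)=C\Cl)c(OCc2ccccc2)c(CO[Si](c2ccccc2)(c2ccccc2)C(C)(C)C)c1OCOC
F6 | step 14 | tert-butyl 4-(benzyloxy)-5-{[3-(benzyloxy)-3-oxoprop-1-yn-1-yl]oxy}-3-{[(tert-butyldiphenylsilyl)oxy]methyl}-6-formyl-2-(methoxymethoxy)benzoate | CC(C)(C)OC(=O)c1c(C=O)c(OC#CC(=O)OCc2ccccc2)c(OCc2ccccc2)c(CO[Si](c2ccccc2)(c2ccccc2)C(C)(C)C)c1OCOC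
F7 | step 14 | benzyl 2-[2-(benzyloxy)-5-(tert-butoxycarbonyl)-3-{[(tert-butyldiphenylsilyl)oxy]methyl}-6-formyl-4-(methoxymethoxy)phenoxy]-3-bromo-4-(methoxymethoxy)-6-methylbenzoate | Cc1cc(OCOC)c(Br)c(Oc2c(C=O)c(C(=O)OC(C)(C)C)c(OCOC)c(CO[Si](c3ccccc3)(c3ccccc3)C(C)(C)C)c2OCc2ccccc2)c1C(=O)OCc1ccccc1
F8 | step 10 | tert-butyl 4-(benzyloxy)-5-{[3-(benzyloxy)-1-bromo-3-oxoprop-1-en-1-yl]oxy}-3-{[(tert-butyldiphenylsilyl)oxy]methyl}-2-(methoxymethoxy)benzoate (mixture of double-bond isomers) | CC(C)(C)OC(=O)c1cc(OC(Br)=CC(=O)OCc2ccccc2)c(OCc2ccccc2)c(CO[Si](c2ccccc2)(c2ccccc2)C(C)(C)C)c1OCOC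
A1 | alternative 1 | depsidone phthalide with ring B methyl and methyl ether | Cc1cc(OC)c(C=O)c2c1C(=O)Oc1c(C)c(OC)c3c(c1O2)COC3=O
A2 | alternative 2 | tert-butyl 4-(benzyloxy)-6-formyl-2-hydroxy-3-methyl-5-[(triisopropylsilyl)oxy]benzoate | CC(C)(C)OC(=O)c1c(O)c(C)c(OCc2ccccc2)c(O[Si](C(C)C)(C(C)C)C(C)C)c1C=O
A3 | alternative 3 | protected depsidone phthalide with ring B ethyl ether, ring A dioxolane and silyloxymethyl group | Cc1cc(OC)c(C3OCCO3)c2c1C(=O)Oc1c(CO[Si](C)(C)C(C)(C)C)c(OCC)c3c(c1O2)COC3=O
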